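Read the two simulated runs side by side; they look nearly the same.

| flask | starting material | gas phase | protic impurity | free catalyst | remark | time |
|---|---|---|---|---|---|---|
| midnight | 0.12 M | 9.3 mM (held) | 0.030 M | 12 mM | run made earlier |  |
| summer | 0.12 M | 9.3 mM (held) | 0.045 M | 12 mM | run made earlier |  |
| flask | 0.12 M | 9.3 mM (held) | 0.0600 M | 12 mM |  | 5.0 min |

| run | time / min | target / % |
|---|---|---|
| midnight | 0.417 | 2.7 |
| midnight | 0.833 | 5.3 |
| midnight | 1.33 | 8.0 |
| midnight | 1.50 | 8.9 |
| midnight | 2.00 | 12.2 |
| midnight | 2.50 | 15.0 |
| midnight | 3.00 | 16.5 |
| summer | 0.250 | 1.8 |
| summer | 0.333 | 2.4 |
| summer | 0.500 | 3.6 |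
| summer | 0.833 | 5.9 |
| summer | 1.33 | 8.4 |
| summer | 2.00 | 12.0 |
| summer | 3.00 | 16.9 |

(readings scatter by 0.5 percentage points)

- the target standing at 5.0 min, as a percentage of the starting material charged
- the change that raises the amount of target at 5.0 min, in percent of the starting material charged most ("none" if none brings more than 2 percentage points) (larch / elm / alder / none)
- amount of target at 5.0 min, in percent of the starting material charged, after elm

- larch: doubling the transfer coefficient of the gas phase, all else as stated
- elm: doubling the saturation concentration of gas phase, all else as stated
- alder: doubling the amount of free catalyst, all else as stated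

- at the start none of the gas is dissolved
- reactions considered so far: gas phase <-> dissolved gas; starting material + dissolved gas + free catalyst -> free catalyst + target; dissolved gas + free catalyst -> spent catalyst; starting material + protic impurity -> quenched substrate

1. At 3.00 min the midnight run stands at 16.5% and the summer run at 16.9%, though summer holds 0.045 M of protic impurity against 0.030 M. That gap of 0.4 percentage points is smaller than the scatter of one reading, so the two runs are read as one curve and averaged.

2. Up to 0.833 min the averaged target climbs at 0.0672 min⁻¹ as a fraction of the charge. The first midnight reading alone gives 0.0647 min⁻¹, so no gas lag shows. From there to 3.00 min the slope is 0.0512 min⁻¹.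

3. The midpoints of these two stretches lie 1.50 min apart, so the slope sinks at 0.181 min⁻¹. This is the fade rate, a pseudo-first-order loss of slope, and it is a reading with the scatter of the points. Its inverse is 5.52 min, close to the asked time, so the flask is read where the fade has taken hold.

4. My reckoning sets the target at S(1 − exp(−fade rate × time))/fade rate, leaving the extra protic impurity out: 22.1%. Both the target step and the catalyst death are first-order in [dissolved gas], so elm doubles slope and fade together and gives 31.0%. Alder doubles the slope and keeps the fade, which gives 44.2% with [starting material] held at its charge. The readings show no lag for larch to shorten. I choose alder.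

5. The forecast says 24%, alder and 37%. It reads a decay of 0.12 per minute, where my reading is 0.181 min⁻¹, and it holds that “Elm doubles the rate but also doubles catalyst death”. Both reckonings hold that rule for elm and part in its number, 31.0% against 37%.

6. The flask gives 21.1%, best alder with a gain of 15 points, and 29.6% after elm.

    gas phase ⇌ dissolved gas, rate k1*(csat - [dissolved gas]) (kL = 0.190 s⁻¹)
    starting material + dissolved gas + free catalyst → free catalyst + target (k = 13.0 M⁻² s⁻¹)
    dissolved gas + free catalyst → spent catalyst (k = 0.310 M⁻¹ s⁻¹)
    starting material + protic impurity → quenched substrate (k = 0.0220 M⁻¹ s⁻¹)

The fade rate, read from the earlier runs, leaves 40.4% of the first slope at 5.00 min; in the flask at that time free catalyst stands at 45.0% of its charge. Catalyst death is part of why the target stands where it does at the asked time, together with the early hour of the reading: without that step the flask holds 28.4% at the asked time, and left until 50.0 min it holds 30.8%. The neighbour charged with 0.030 M of free catalyst keeps 47.6% of its free catalyst at 5.00 min, against the flask's 45.0%, and its target stands at 42.3%.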